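**Retrosynthetic overview**
- The target is the (7R,8R) syn-diol. C7 is set last, by Felkin–Anh reduction of a C7 aryl ketone made from a ring B aryllithium and a C8–C9 Weinreb amide.
- C8 is set by alkylating an Evans benzyloxyacetyl imide with the ring C benzylic bromide (this forms C8–C9).
- The strategy rests on ring C, which is pentasubstituted: contiguous oxygens at C4, C5 and C6, hydrogen at C3, allyl at C2 and C9 on C1. Ring C is the only ring built. It comes from a squarate-derived 4-chlorocyclobutenone and a (Z)-alkenylstannane by Stille coupling, 4π ring opening and 6π ring closure; ring B and both 4-allylphenyl rings are bought as arenes.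
- Both diaryl ethers are made by Chan–Lam arylation: on ring B before coupling, on ring C at the free C6–OH that the benzannulation delivers.
- Isopropyl and benzyl ethers are exchanged for silyl ethers while C7 is still a ketone, so the last step is a fluoride deprotection and no Lewis acid meets the para-oxygenated benzylic C7 alcohol.

Key step: step 7

Remark: C7 and C8 are the carbinol carbons, C9 is the CH2 on ring C, ring C is numbered C1 (bears C9) to C6 (bears the aryloxy group) and ring B is the aryl group on C7; the THP acetal carbon is carried as a racemate until step 9, and 5-bromo-2,3-dihydroxybenzaldehyde is taken as a catalogue compound.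

**Route**

Step 1
Reactants: 1 diisopropyl squarate
Product: 2 4-hydroxy-2,3-diisopropoxycyclobut-2-en-1-one (racemic)
Conditions: LiAlH(OtBu)3, THF, −78 to −20 °C; cold aq. NH4Cl
Reagents that add atoms: none
Why: Partial carbonyl reduction with the mild, bulky hydride LiAlH(OtBu)3 should stop after 1,2-addition to one of the two equivalent carbonyls, and a cold non-acidic work-up keeps the acid-labile hydroxy ketone intact (its stereocentre is racemic and is lost in step 7).

Step 2
Reactants: 2 4-hydroxy-2,3-diisopropoxycyclobut-2-en-1-one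
Product: 3 4-chloro-2,3-diisopropoxycyclobut-2-en-1-one (racemic)
Conditions: SOCl2, pyridine, CH2Cl2, −20 to 0 °C; used without storage
Reagents that add atoms: thionyl chloride, O=S(Cl)Cl
Why: Deoxychlorination of an α-hydroxy ketone with SOCl2/pyridine (chlorosulfite, then chloride displacement α to the carbonyl) is the classical route to α-chloro ketones, and base and low temperature should suppress ionisation with loss of an isopropyl group.

Step 3
Reactants: 4 propargyl alcohol; 5 allyl bromide
Product: 6 hex-5-en-2-yn-1-ol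
Conditions: CuI (10 mol%), K2CO3, Bu4NBr (10 mol%), DMF, rt
Reagents that add atoms: none
Why: Copper-catalysed allylation of the terminal alkyne (copper acetylide alkylation) should join the allyl group at carbon and leave the hydroxyl free.

Step 4
Reactants: 6 hex-5-en-2-yn-1-ol
Product: 8 (Z)-3-iodohexa-2,5-dien-1-ol, via cyclic alkenylalanate 7 (not isolated)
Conditions: NaAlH2(OCH2CH2OMe)2, Et2O, 0 °C to rt; EtOAc; then I2, THF, −78 to 0 °C
Reagents that add atoms: iodine, II
Why: Hydroxyl-directed trans-hydroalumination of the propargylic alcohol puts hydride on the carbon next to the carbinol and aluminium on the allyl-bearing carbon in a five-membered alanate, and iodinolysis with retention gives the (Z)-3-iodo allylic alcohol.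

Step 5
Reactants: 8 (Z)-3-iodohexa-2,5-dien-1-ol
Product: 9 2-[(Z)-3-iodohexa-2,5-dien-1-yloxy]tetrahydro-2H-pyran
Conditions: 3,4-dihydro-2H-pyran, PPTS (cat.), CH2Cl2, rt
Reagents that add atoms: 3,4-dihydro-2H-pyran, C1=COCCC1
Why: Acid-catalysed THP acetal formation gives an ether that tolerates t-BuLi, palladium and copper and is later removed without an oxidant, which matters because C9 becomes an electron-rich benzylic position that an oxidatively cleaved benzyl-type ether would not spare.

Step 6
Reactants: 9 2-[(Z)-3-iodohexa-2,5-dien-1-yloxy]tetrahydro-2H-pyran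
Product: 11 tributyl[(Z)-1-(tetrahydro-2H-pyran-2-yloxy)hexa-2,5-dien-3-yl]stannane, via alkenyllithium 10 (not isolated)
Conditions: t-BuLi (2.1 equiv), Et2O, −78 °C; then Bu3SnCl, −78 °C to rt
Reagents that add atoms: tributyltin chloride, CCCC[Sn](Cl)(CCCC)CCCC
Why: Iodine–lithium exchange and stannylation of the alkenyllithium both proceed with retention of alkene geometry, so tin ends on the allyl-bearing carbon cis to the CH2O group.

Step 7
Reactants: 3 4-chloro-2,3-diisopropoxycyclobut-2-en-1-one; 11 tributyl[(Z)-1-(tetrahydro-2H-pyran-2-yloxy)hexa-2,5-dien-3-yl]stannane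
Product: 15 3-allyl-5,6-diisopropoxy-2-[(tetrahydro-2H-pyran-2-yloxy)methyl]phenol (ring C phenol), via 4-alkenylcyclobutenone 12 (not isolated), via dienylketene 13 (not isolated), via cyclohexa-2,4-dienone 14 (not isolated)
Conditions: Pd2(dba)3 (2.5 mol%), P(2-furyl)3 (10 mol%), dioxane, 50 °C, then 100 °C
Reagents that add atoms: none
Why: Oxidative addition of the cyclobutenyl C–Cl bond of 3 to zerovalent palladium, transfer of the alkenyl group from tin with retention and reductive elimination (Stille coupling) should forge the C2–C3 bond of ring C in 12. On heating, 12 should open by a conrotatory 4π electrocyclic reaction to dienylketene 13, and a disrotatory 6π electrocyclisation then joins the ketene carbon to the alkene carbon that bears C9 (bond C6–C1), after which 14 tautomerises to the phenol. The closest known reaction type is the palladium-catalysed coupling of 4-chlorocyclobutenones with alkenylstannanes followed by thermal benzannulation; the 2,3-dialkoxy chloride is simply a new member of that substrate family. No stereocentre is created, because the sp3 ring carbon of 14 aromatises. The substitution pattern follows from connectivity alone: the two squarate oxygens become C4–O and C5–O, the carbonyl becomes the free C6–OH, the former C–Cl carbon becomes C3–H, and the stannane supplies C2 with its allyl group and C1 with C9. The selectivity needed is for the ring-opened isomer with the alkenyl group turned inward; the ring opening is reversible, so the outward isomer returns to 12 and only the inward isomer is consumed by cyclisation.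

Step 8
Reactants: 15 ring C phenol; 16 4-allylphenylboronic acid
Product: 17 2-{[6-allyl-2-(4-allylphenoxy)-3,4-diisopropoxybenzyl]oxy}tetrahydro-2H-pyran
Conditions: Cu(OAc)2 (1.5 equiv), pyridine, 4 Å molecular sieves, CH2Cl2, dry air, rt
Reagents that add atoms: none
Why: Chan–Lam oxidative O-arylation runs at room temperature under weakly basic conditions that spare the allyl groups, the THP acetal and the isopropyl ethers, and stoichiometric copper with excess boronic acid is chosen because the phenol carries two ortho substituents.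

Step 9
Reactants: 17 2-{[6-allyl-2-(4-allylphenoxy)-3,4-diisopropoxybenzyl]oxy}tetrahydro-2H-pyran
Product: 18 [6-allyl-2-(4-allylphenoxy)-3,4-diisopropoxyphenyl]methanol
Conditions: PPTS (cat.), MeOH, 40 °C
Reagents that add atoms: none
Why: Mild acid-catalysed transacetalisation to methanol (THP cleavage) should free the primary benzylic alcohol without ionising it.

Step 10
Reactants: 18 [6-allyl-2-(4-allylphenoxy)-3,4-diisopropoxyphenyl]methanol
Product: 19 1-allyl-3-(4-allylphenoxy)-2-(bromomethyl)-4,5-diisopropoxybenzene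
Conditions: CBr4, PPh3, CH2Cl2, 0 °C; used at once
Reagents that add atoms: carbon tetrabromide, BrC(Br)(Br)Br
Why: Appel bromination converts the primary benzylic alcohol to the bromide under neutral conditions, which avoids ionisation of this electron-rich position and the cyclisation onto the neighbouring aryloxy ring that ionisation would invite.

Step 11
Reactants: 20 (S)-4-benzyloxazolidin-2-one; 21 benzyloxyacetyl chloride
Product: 23 (S)-4-benzyl-3-[2-(benzyloxy)acetyl]oxazolidin-2-one, via lithiated oxazolidinone 22 (not isolated)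
Conditions: n-BuLi, THF, −78 °C; then 21, −78 to 0 °C
Reagents that add atoms: none
Why: N-acylation of the lithiated oxazolidinone with the acid chloride gives the glycolyl imide whose carbonyl carbon becomes C7 and whose CH2 becomes C8.

Step 12
Reactants: 23 (S)-4-benzyl-3-[2-(benzyloxy)acetyl]oxazolidin-2-one; 19 1-allyl-3-(4-allylphenoxy)-2-(bromomethyl)-4,5-diisopropoxybenzene
Product: 25 (S)-4-benzyl-3-{(2R)-3-[6-allyl-2-(4-allylphenoxy)-3,4-diisopropoxyphenyl]-2-(benzyloxy)propanoyl}oxazolidin-2-one, via sodium (Z)-enolate 24 (not isolated)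
Conditions: 23 (2.5 equiv), NaN(SiMe3)2, THF, −78 °C; then 19, −78 to −40 °C
Reagents that add atoms: none
Why: Evans-type alkylation of the chelated sodium (Z)-enolate of the glycolyl imide with the reactive benzylic bromide forms C8–C9, and because the benzyl group of the (S)-auxiliary blocks one enolate face the electrophile enters from the other and C8 is set as R.

Step 13
Reactants: 25 alkylated imide
Product: 26 (2R)-3-[6-allyl-2-(4-allylphenoxy)-3,4-diisopropoxyphenyl]-2-(benzyloxy)-N-methoxy-N-methylpropanamide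
Conditions: MeNH(OMe)·HCl, AlMe3, CH2Cl2, 0 °C to rt
Reagents that add atoms: N,O-dimethylhydroxylamine hydrochloride, CNOC.Cl
Why: Aluminium amide transamination of the acyl oxazolidinone (Weinreb amide formation) attacks the exocyclic carbonyl and releases the auxiliary without touching C8.

Step 14
Reactants: 27 5-bromo-2,3-dihydroxybenzaldehyde
Product: 28 5-bromo-2,3-diisopropoxybenzaldehyde
Conditions: 2-bromopropane, K2CO3, DMF, 60 °C
Reagents that add atoms: 2-bromopropane, CC(C)Br
Why: Williamson O-alkylation of both phenols gives isopropyl ethers that withstand peracid, copper and organolithium reagents.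

Step 15
Reactants: 28 5-bromo-2,3-diisopropoxybenzaldehyde
Product: 30 5-bromo-2,3-diisopropoxyphenol, via aryl formate 29 (not isolated)
Conditions: mCPBA, CH2Cl2, 0 °C to rt; then MeOH, Et3N (cat.)
Reagents that add atoms: 3-chloroperoxybenzoic acid, OOC(=O)c1cccc(Cl)c1
Why: Baeyer–Villiger oxidation of the ortho-alkoxy benzaldehyde proceeds with aryl migration to the formate (Dakin-type), and methanolysis of the formate liberates the phenol.

Step 16
Reactants: 30 5-bromo-2,3-diisopropoxyphenol; 16 4-allylphenylboronic acid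
Product: 31 1-(4-allylphenoxy)-5-bromo-2,3-diisopropoxybenzene
Conditions: Cu(OAc)2, pyridine, 4 Å molecular sieves, CH2Cl2, dry air, rt
Reagents that add atoms: none
Why: Chan–Lam O-arylation of a phenol with a single ortho substituent is a standard case and leaves the aryl bromide and the allyl group untouched.

Step 17
Reactants: 31 1-(4-allylphenoxy)-5-bromo-2,3-diisopropoxybenzene; 26 Weinreb amide
Product: 34 (2R)-3-[6-allyl-2-(4-allylphenoxy)-3,4-diisopropoxyphenyl]-1-[3-(4-allylphenoxy)-4,5-diisopropoxyphenyl]-2-(benzyloxy)propan-1-one, via aryllithium 32 (not isolated), via lithium hemiaminal 33 (not isolated)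
Conditions: 31, t-BuLi (2 equiv), THF, −78 °C; then 26, −78 to −40 °C; aq. NH4Cl
Reagents that add atoms: none
Why: Bromine–lithium exchange gives the ring B aryllithium, which adds only once to the Weinreb amide because the chelated tetrahedral lithium hemiaminal persists until work-up, giving the C7 ketone with C8 unchanged.

Step 18
Reactants: 34 benzyloxy ketone
Product: 35 (2R)-3-[6-allyl-2-(4-allylphenoxy)-3,4-dihydroxyphenyl]-1-[3-(4-allylphenoxy)-4,5-dihydroxyphenyl]-2-hydroxypropan-1-one
Conditions: BCl3 (excess), C6HMe5, CH2Cl2, −78 to 0 °C; MeOH quench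
Reagents that add atoms: none
Why: Lewis acid dealkylation with BCl3 cleaves the four aryl isopropyl ethers and the benzyl ether while C7 is still a ketone, so no ionisable para-oxygenated benzylic C–O bond is present, pentamethylbenzene traps the benzyl cation, and the diaryl ethers and allyl groups should survive at low temperature.

Step 19
Reactants: 35 pentahydroxy ketone
Product: 36 (2R)-3-[6-allyl-2-(4-allylphenoxy)-3,4-bis(tert-butyldimethylsilyloxy)phenyl]-1-[3-(4-allylphenoxy)-4,5-bis(tert-butyldimethylsilyloxy)phenyl]-2-(tert-butyldimethylsilyloxy)propan-1-one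
Conditions: TBSCl, imidazole, DMAP (cat.), DMF, rt to 40 °C
Reagents that add atoms: tert-butyldimethylsilyl chloride, CC(C)(C)[Si](C)(C)Cl
Why: Silylation of the four phenols and the C8 hydroxyl with TBSCl/imidazole installs fluoride-labile groups under conditions too mild to enolise the ketone, and makes the C8 oxygen a bulky, non-chelating substituent for the reduction.

Step 20
Reactants: 36 pentasilylated ketone
Product: 37 (1R,2R)-3-[6-allyl-2-(4-allylphenoxy)-3,4-bis(tert-butyldimethylsilyloxy)phenyl]-1-[3-(4-allylphenoxy)-4,5-bis(tert-butyldimethylsilyloxy)phenyl]-2-(tert-butyldimethylsilyloxy)propan-1-ol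
Conditions: LiBH(s-Bu)3, THF, −78 °C
Reagents that add atoms: none
Why: Felkin–Anh reduction of the α-silyloxy ketone with the bulky, non-chelating hydride LiBH(s-Bu)3 holds the C8–OSi bond anti to the incoming hydride, which passes the C8 hydrogen, so the new C7 stereocentre should be R and the diol syn (substrate control from C8; a chelating benzyl ether would have directed the hydride to the other face).

Step 21
Reactants: 37 silylated carbinol
Product: 38 (1R,2R)-3-[6-allyl-2-(4-allylphenoxy)-3,4-dihydroxyphenyl]-1-[3-(4-allylphenoxy)-4,5-dihydroxyphenyl]propane-1,2-diol (target, CNP0287568.1)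
Conditions: Bu4NF, AcOH, THF, 0 °C to rt, under argon
Reagents that add atoms: none
Why: Fluoride-mediated desilylation buffered with acetic acid removes all five silyl groups under near-neutral conditions that neither ionise the para-hydroxybenzylic C7 alcohol nor oxidise the catechols.

**Compound list**

1 | diisopropyl squarate | CC(C)OC1=C(OC(C)C)C(=O)C1=O | starting material
2 | 4-hydroxy-2,3-diisopropoxycyclobut-2-en-1-one (racemic) | CC(C)OC1=C(OC(C)C)C(=O)C1O | intermediate
3 | 4-chloro-2,3-diisopropoxycyclobut-2-en-1-one (racemic) | CC(C)OC1=C(OC(C)C)C(=O)C1Cl | intermediate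
4 | propargyl alcohol | C#CCO | starting material
5 | allyl bromide | C=CCBr | starting material
6 | hex-5-en-2-yn-1-ol | OCC#CCC=C | intermediate
7 | sodium cyclic alkenylalanate (ring O–Al–C(allyl)=CH–CH2, two 2-methoxyethoxy groups on Al) | C=CCC1=CCO[Al-]1(OCCOC)OCCOC.[Na+] | intermediate (not isolated)
8 | (Z)-3-iodohexa-2,5-dien-1-ol | C=CC/C(I)=C/CO | intermediate
9 | 2-[(Z)-3-iodohexa-2,5-dien-1-yloxy]tetrahydro-2H-pyran | C=CC/C(I)=C/COC1CCCCO1 | intermediate
10 | [(E)-1-(tetrahydro-2H-pyran-2-yloxy)hexa-2,5-dien-3-yl]lithium | C=CC/C([Li])=C/COC1CCCCO1 | intermediate (not isolated)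
11 | tributyl[(Z)-1-(tetrahydro-2H-pyran-2-yloxy)hexa-2,5-dien-3-yl]stannane | C=CC/C(=C/COC1CCCCO1)[Sn](CCCC)(CCCC)CCCC | intermediate
12 | 2,3-diisopropoxy-4-[(Z)-1-(tetrahydro-2H-pyran-2-yloxy)hexa-2,5-dien-3-yl]cyclobut-2-en-1-one | CC(C)OC1=C(OC(C)C)C(=O)C1/C(CC=C)=C\COC2CCCCO2 | intermediate (not isolated)
13 | (3E,5Z)-5-allyl-2,3-diisopropoxy-7-(tetrahydro-2H-pyran-2-yloxy)hepta-1,3,5-trien-1-one (dienylketene) | O=C=C(OC(C)C)/C(OC(C)C)=C\C(CC=C)=C/COC1CCCCO1 | intermediate (not isolated)
14 | 5-allyl-2,3-diisopropoxy-6-[(tetrahydro-2H-pyran-2-yloxy)methyl]cyclohexa-2,4-dien-1-one | O=C1C(OC(C)C)=C(OC(C)C)C=C(CC=C)C1COC2CCCCO2 | intermediate (not isolated)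
15 | 3-allyl-5,6-diisopropoxy-2-[(tetrahydro-2H-pyran-2-yloxy)methyl]phenol (ring C phenol) | C=CCc1cc(OC(C)C)c(OC(C)C)c(O)c1COC2CCCCO2 | intermediate
16 | 4-allylphenylboronic acid | C=CCc1ccc(B(O)O)cc1 | starting material
17 | 2-{[6-allyl-2-(4-allylphenoxy)-3,4-diisopropoxybenzyl]oxy}tetrahydro-2H-pyran | C=CCc1ccc(Oc2c(OC(C)C)c(OC(C)C)cc(CC=C)c2COC3CCCCO3)cc1 | intermediate
18 | [6-allyl-2-(4-allylphenoxy)-3,4-diisopropoxyphenyl]methanol | C=CCc1ccc(Oc2c(OC(C)C)c(OC(C)C)cc(CC=C)c2CO)cc1 | intermediate
19 | 1-allyl-3-(4-allylphenoxy)-2-(bromomethyl)-4,5-diisopropoxybenzene | C=CCc1ccc(Oc2c(OC(C)C)c(OC(C)C)cc(CC=C)c2CBr)cc1 | intermediate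
20 | (S)-4-benzyloxazolidin-2-one | O=C1N[C@@H](Cc2ccccc2)CO1 | starting material
21 | benzyloxyacetyl chloride | O=C(Cl)COCc1ccccc1 | starting material
22 | N-lithio-(S)-4-benzyloxazolidin-2-one | O=C1N([Li])[C@@H](Cc2ccccc2)CO1 | intermediate (not isolated)
23 | (S)-4-benzyl-3-[2-(benzyloxy)acetyl]oxazolidin-2-one | O=C(COCc1ccccc1)N2C(=O)OC[C@@H]2Cc3ccccc3 | intermediate
24 | sodium (Z)-enolate of 23 | [Na]O/C(=C\OCc1ccccc1)N2C(=O)OC[C@@H]2Cc3ccccc3 | intermediate (not isolated)
25 | (S)-4-benzyl-3-{(2R)-3-[6-allyl-2-(4-allylphenoxy)-3,4-diisopropoxyphenyl]-2-(benzyloxy)propanoyl}oxazolidin-2-one | O=C([C@H](OCc1ccccc1)Cc2c(CC=C)cc(OC(C)C)c(OC(C)C)c2Oc3ccc(CC=C)cc3)N4C(=O)OC[C@@H]4Cc5ccccc5 | intermediate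
26 | (2R)-3-[6-allyl-2-(4-allylphenoxy)-3,4-diisopropoxyphenyl]-2-(benzyloxy)-N-methoxy-N-methylpropanamide | CON(C)C(=O)[C@H](OCc1ccccc1)Cc2c(CC=C)cc(OC(C)C)c(OC(C)C)c2Oc3ccc(CC=C)cc3 | intermediate
27 | 5-bromo-2,3-dihydroxybenzaldehyde | O=Cc1cc(Br)cc(O)c1O | starting material
28 | 5-bromo-2,3-diisopropoxybenzaldehyde | O=Cc1cc(Br)cc(OC(C)C)c1OC(C)C | intermediate
29 | 5-bromo-2,3-diisopropoxyphenyl formate | O=COc1cc(Br)cc(OC(C)C)c1OC(C)C | intermediate (not isolated)
30 | 5-bromo-2,3-diisopropoxyphenol | Oc1cc(Br)cc(OC(C)C)c1OC(C)C | intermediate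
31 | 1-(4-allylphenoxy)-5-bromo-2,3-diisopropoxybenzene | C=CCc1ccc(Oc2cc(Br)cc(OC(C)C)c2OC(C)C)cc1 | intermediate
32 | [3-(4-allylphenoxy)-4,5-diisopropoxyphenyl]lithium | C=CCc1ccc(Oc2cc([Li])cc(OC(C)C)c2OC(C)C)cc1 | intermediate (not isolated)
33 | lithium hemiaminal from 32 and 26 (new tetrahedral carbon undefined, C8 R) | [Li]OC(c1cc(Oc2ccc(CC=C)cc2)c(OC(C)C)c(OC(C)C)c1)(N(C)OC)[C@H](OCc3ccccc3)Cc4c(CC=C)cc(OC(C)C)c(OC(C)C)c4Oc5ccc(CC=C)cc5 | intermediate (not isolated)
34 | (2R)-3-[6-allyl-2-(4-allylphenoxy)-3,4-diisopropoxyphenyl]-1-[3-(4-allylphenoxy)-4,5-diisopropoxyphenyl]-2-(benzyloxy)propan-1-one | O=C(c1cc(Oc2ccc(CC=C)cc2)c(OC(C)C)c(OC(C)C)c1)[C@H](OCc3ccccc3)Cc4c(CC=C)cc(OC(C)C)c(OC(C)C)c4Oc5ccc(CC=C)cc5 | intermediate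
35 | (2R)-3-[6-allyl-2-(4-allylphenoxy)-3,4-dihydroxyphenyl]-1-[3-(4-allylphenoxy)-4,5-dihydroxyphenyl]-2-hydroxypropan-1-one | O=C(c1cc(Oc2ccc(CC=C)cc2)c(O)c(O)c1)[C@H](O)Cc3c(CC=C)cc(O)c(O)c3Oc4ccc(CC=C)cc4 | intermediate
36 | penta(tert-butyldimethylsilyl) ether of 35 (four aryl-O and the C8-O silylated, C8 R) | O=C(c1cc(Oc2ccc(CC=C)cc2)c(O[Si](C)(C)C(C)(C)C)c(O[Si](C)(C)C(C)(C)C)c1)[C@H](O[Si](C)(C)C(C)(C)C)Cc3c(CC=C)cc(O[Si](C)(C)C(C)(C)C)c(O[Si](C)(C)C(C)(C)C)c3Oc4ccc(CC=C)cc4 | intermediate
37 | (1R,2R)-carbinol from 36 (C7-OH free, C8-O and four aryl-O silylated) | C=CCc1ccc(Oc2cc([C@@H](O)[C@H](O[Si](C)(C)C(C)(C)C)Cc3c(CC=C)cc(O[Si](C)(C)C(C)(C)C)c(O[Si](C)(C)C(C)(C)C)c3Oc4ccc(CC=C)cc4)cc(O[Si](C)(C)C(C)(C)C)c2O[Si](C)(C)C(C)(C)C)cc1 | intermediate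
38 | (1R,2R)-3-[6-allyl-2-(4-allylphenoxy)-3,4-dihydroxyphenyl]-1-[3-(4-allylphenoxy)-4,5-dihydroxyphenyl]propane-1,2-diol | C=CCc1ccc(Oc2cc([C@@H](O)[C@H](O)Cc3c(CC=C)cc(O)c(O)c3Oc3ccc(CC=C)cc3)cc(O)c2O)cc1 | target

**Step count and risks**

Total step count: 21. Longest linear sequence: 15 steps (from 4 through steps 3–10, 12, 13 and 17–21 to 38).

Steps most likely to fail:

1. Step 7 (together with step 2, which feeds it). The dialkoxy chloride may ionise and lose an isopropyl group before oxidative addition, and transmetalation of the α-branched stannane may be too slow to compete with decomposition. The fallback sets out from 9 and 1, avoids the chloride and the tin reagent, and returns at 17. Iodine–lithium exchange of 9 (t-BuLi, Et2O, −78 °C) gives 10, which adds to one carbonyl of diisopropyl squarate 1. The lithium alkoxide is silylated in the flask (TBSOTf) to 4-(tert-butyldimethylsilyloxy)-2,3-diisopropoxy-4-[(Z)-1-(tetrahydro-2H-pyran-2-yloxy)hexa-2,5-dien-3-yl]cyclobut-2-en-1-one F1. Thermolysis of this compound (toluene, 110 °C) by the same 4π opening and 6π closure should give 3-allyl-4-(tert-butyldimethylsilyloxy)-5,6-diisopropoxy-2-[(tetrahydro-2H-pyran-2-yloxy)methyl]phenol F2, which has the correct ring C but an extra oxygen at C3. Chan–Lam arylation with 16 as in step 8 gives the corresponding 4-allylphenyl ether F3. Bu4NF in THF frees the C3 phenol 2-allyl-4-(4-allylphenoxy)-5,6-diisopropoxy-3-[(tetrahydro-2H-pyran-2-yloxy)methyl]phenol F4. Tf2O/pyridine converts it to the aryl triflate F5, and palladium-catalysed reduction (Pd(OAc)2, dppf, HCO2H, Et3N, DMF, 70 °C) removes the C3 oxygen to give 17.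

2. Step 8. O-arylation at a phenol flanked by two ortho substituents may be sluggish, and copper-mediated oxidation of the electron-rich phenol may compete. The fallback sets out from 15 and returns at 17. Ullmann-type coupling with 1-bromo-4-iodobenzene (CuI, picolinic acid, K3PO4, DMSO, 80 °C, conditions suited to hindered phenols) reacts at the iodide and gives 2-{[6-allyl-2-(4-bromophenoxy)-3,4-diisopropoxybenzyl]oxy}tetrahydro-2H-pyran F6. Stille allylation of the aryl bromide (allyl-SnBu3, Pd(PPh3)4, LiCl, DMF, 90 °C) then installs the allyl group and gives 17.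

3. Step 20. Facial selectivity of hydride delivery may be poor if the Felkin–Anh preference of the α-silyloxy ketone is weak. The fallback sets out from 36 and returns at 37 with no new compound: the substrate-controlled hydride is replaced by catalyst-controlled asymmetric transfer hydrogenation of the aryl ketone with RuCl[(S,S)-TsDPEN](p-cymene) in HCO2H/Et3N. With the aryl group as the recognised substituent this should deliver the same C7 configuration (R), independent of the bias from C8.

Further compounds
F1 | step 7 | 4-(tert-butyldimethylsilyloxy)-2,3-diisopropoxy-4-[(Z)-1-(tetrahydro-2H-pyran-2-yloxy)hexa-2,5-dien-3-yl]cyclobut-2-en-1-one | CC(C)OC1=C(OC(C)C)C(=O)C1(O[Si](C)(C)C(C)(C)C)/C(CC=C)=C\COC2CCCCO2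
F2 | step 7 | 3-allyl-4-(tert-butyldimethylsilyloxy)-5,6-diisopropoxy-2-[(tetrahydro-2H-pyran-2-yloxy)methyl]phenol | C=CCc1c(O[Si](C)(C)C(C)(C)C)c(OC(C)C)c(OC(C)C)c(O)c1COC2CCCCO2
F3 | step 7 | 2-{[6-allyl-2-(4-allylphenoxy)-5-(tert-butyldimethylsilyloxy)-3,4-diisopropoxybenzyl]oxy}tetrahydro-2H-pyran | C=CCc1ccc(Oc2c(OC(C)C)c(OC(C)C)c(O[Si](C)(C)C(C)(C)C)c(CC=C)c2COC3CCCCO3)cc1
F4 | step 7 | 2-allyl-4-(4-allylphenoxy)-5,6-diisopropoxy-3-[(tetrahydro-2H-pyran-2-yloxy)methyl]phenol | C=CCc1ccc(Oc2c(OC(C)C)c(OC(C)C)c(O)c(CC=C)c2COC3CCCCO3)cc1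
F5 | step 7 | 2-allyl-4-(4-allylphenoxy)-5,6-diisopropoxy-3-[(tetrahydro-2H-pyran-2-yloxy)methyl]phenyl trifluoromethanesulfonate | C=CCc1ccc(Oc2c(OC(C)C)c(OC(C)C)c(OS(=O)(=O)C(F)(F)F)c(CC=C)c2COC3CCCCO3)cc1
F6 | step 8 | 2-{[6-allyl-2-(4-bromophenoxy)-3,4-diisopropoxybenzyl]oxy}tetrahydro-2H-pyran | C=CCc1cc(OC(C)C)c(OC(C)C)c(Oc2ccc(Br)cc2)c1COC3CCCCO3
F0 | step 20 | none | none
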